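**Retrosynthetic overview**

- Target 23 comes from global desilylation of the silyl-protected (S)-flavanone 22, which comes from DDQ oxidation of the C4 methoxy carbon of the cis-4-methoxyflavan 21.
- Ring C is the only ring made (rings A and B are bought as arenes). It is formed by an enantioselective inverse-electron-demand oxa-[4+2] addition between a 4-methoxy ortho-quinone methide, released from salicylaldehyde acetal 16, and catechol styrene 19; this forms C3–C4 and O1–C2 and sets C2.
- Acetal 16 comes from 2,4-dihydroxybenzaldehyde (MOM and acetal protection, lithiation at C3 between the two MOM ethers, copper-mediated allylation with Z-bromide 7, deprotection, 4-O-silylation, re-acetalisation). Bromide 7 comes from propargyl alcohol, where anti-carbomagnesiation and iodination fix the Z alkene. Styrene 19 comes from 3,4-dihydroxybenzaldehyde.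
- Structural feature used: ring C splits into a four-atom piece O1–C8a–C4a–C4 that already sits on ring A and a two-atom piece C2–C3 whose C2 bears the electron-rich catechol ring B (so the styrene is nucleophilic at C3). The C4 ketone travels through the ring closure as a C4 methoxy group.

Key step: step 13

Remark 1: the side-chain hydroxyl is carried as a TBDPS ether and the phenols as TBS ethers, because the side-chain ether must outlast the acid of steps 8 and 10.

Remark 2: "IDPi" in step 13 means the C2-symmetric imidodiphosphorimidate HN[P(=NSO2CF3)(O2R*)]2, with R*O2 = 3,3'-bis(4-tert-butylphenyl)-1,1'-binaphthalene-2,2'-diolate. Its sense of induction cannot be predicted with confidence and is to be established on the first run.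

Remark 3: flavanone numbering (O1, C2, C3, C4, C4a, C5–C8, C8a) is used for compounds 20–23.

**Route**

Step 1
Reactants: 1 propargyl alcohol
Product: 3 (Z)-3-iodo-2-methylprop-2-en-1-ol, via bis(bromomagnesium) alkenyl alkoxide 2 (not isolated)
Conditions: MeMgBr (2.5 equiv), CuI (10 mol %), THF, −10 °C→rt; then I2, −20 °C→rt
Reagents that add atoms: methylmagnesium bromide, C[Mg]Br; iodine, II
Why: Copper-catalysed anti-carbomagnesiation of the propargylic alkoxide puts methyl on C2 and magnesium on C3 inside an alkoxide chelate, and iodinolysis with retention should give the vinyl iodide with iodine cis to CH2OH, which fixes the Z geometry of the side chain.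

Step 2
Reactants: 3 (Z)-3-iodo-2-methylprop-2-en-1-ol
Product: 4 (Z)-tert-butyl[(3-iodo-2-methylprop-2-en-1-yl)oxy]diphenylsilane
Conditions: TBDPSCl, imidazole, CH2Cl2, 0 °C→rt
Reagents that add atoms: tert-butyldiphenylsilyl chloride, CC(C)(C)[Si](Cl)(c1ccccc1)c1ccccc1
Why: Imidazole-promoted silylation of a primary alcohol; the bulky TBDPS group is chosen for its acid stability and because it migrates slowly in step 3.

Step 3
Reactants: 4 (Z)-tert-butyl[(3-iodo-2-methylprop-2-en-1-yl)oxy]diphenylsilane
Product: 6 (Z)-4-(tert-butyldiphenylsilyloxy)-3-methylbut-2-en-1-ol, via vinyllithium 5 (not isolated)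
Conditions: t-BuLi (2.1 equiv), Et2O, −78 °C; then monomeric CH2O (from cracked paraformaldehyde), −78 °C→0 °C
Reagents that add atoms: formaldehyde, C=O
Why: Iodine–lithium exchange proceeds with retention at the sp2 carbon and the vinyllithium adds to formaldehyde (1,2-addition), so the new CH2OH should end cis to CH2OSi; ether solvent and low temperature suppress 1,4 O-to-C silyl migration.

Step 4
Reactants: 6 (Z)-4-(tert-butyldiphenylsilyloxy)-3-methylbut-2-en-1-ol
Product: 7 (Z)-[(4-bromo-2-methylbut-2-en-1-yl)oxy](tert-butyl)diphenylsilane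
Conditions: CBr4, PPh3, CH2Cl2, 0 °C
Reagents that add atoms: carbon tetrabromide, BrC(Br)(Br)Br
Why: Appel bromination replaces the primary allylic hydroxyl by SN2 under neutral conditions, so the alkene geometry and the silyl ether should be untouched.

Step 5
Reactants: 8 2,4-dihydroxybenzaldehyde
Product: 9 2,4-bis(methoxymethoxy)benzaldehyde
Conditions: MOMCl (3 equiv), iPr2NEt (4 equiv), CH2Cl2, 0 °C→rt
Reagents that add atoms: chloromethyl methyl ether, COCCl
Why: Base-mediated O-alkylation (MOM protection) of both phenols installs the two ortho-directing groups needed in step 7.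

Step 6
Reactants: 9 2,4-bis(methoxymethoxy)benzaldehyde
Product: 10 1-(dimethoxymethyl)-2,4-bis(methoxymethoxy)benzene
Conditions: HC(OMe)3, MeOH, pyridinium p-toluenesulfonate (PPTS, cat.), 40 °C; then Et3N
Reagents that add atoms: trimethyl orthoformate, COC(OC)OC; methanol, CO
Why: Acid-catalysed acetalisation with the orthoformate as water scavenger masks the aldehyde against n-BuLi, and PPTS is too weak to cleave the aryl MOM ethers.

Step 7
Reactants: 10 1-(dimethoxymethyl)-2,4-bis(methoxymethoxy)benzene; 7 (Z)-[(4-bromo-2-methylbut-2-en-1-yl)oxy](tert-butyl)diphenylsilane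
Product: 13 1-(dimethoxymethyl)-2,4-bis(methoxymethoxy)-3-[(Z)-4-(tert-butyldiphenylsilyloxy)-3-methylbut-2-enyl]benzene, via aryllithium 11 (not isolated), via arylcopper 12 (not isolated)
Conditions: n-BuLi (1.1 equiv), THF, 0 °C; CuI (1.1 equiv), −40 °C; then 7, −78 °C→0 °C
Reagents that add atoms: none
Why: Directed ortho-metalation should occur at C3, the position flanked by both MOM ethers, and the arylcopper formed with CuI should couple with the primary allylic bromide by direct (alpha) substitution with retention of the Z geometry, since gamma attack would have to build a quaternary carbon.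

Step 8
Reactants: 13 1-(dimethoxymethyl)-2,4-bis(methoxymethoxy)-3-[(Z)-4-(tert-butyldiphenylsilyloxy)-3-methylbut-2-enyl]benzene
Product: 14 2,4-dihydroxy-3-[(Z)-4-(tert-butyldiphenylsilyloxy)-3-methylbut-2-enyl]benzaldehyde
Conditions: HCl (2 M aq)/MeOH/THF (1:4:2), 35 °C
Reagents that add atoms: water, O
Why: Acid-catalysed acetal hydrolysis and MOM solvolysis free the aldehyde and both phenols, while the primary TBDPS ether and the trisubstituted alkene should survive dilute HCl because the formyl group lowers the nucleophilicity of the phenols and the allylic oxygen destabilises the tertiary cation needed for chroman formation.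

Step 9
Reactants: 14 2,4-dihydroxy-3-[(Z)-4-(tert-butyldiphenylsilyloxy)-3-methylbut-2-enyl]benzaldehyde
Product: 15 4-(tert-butyldimethylsilyloxy)-2-hydroxy-3-[(Z)-4-(tert-butyldiphenylsilyloxy)-3-methylbut-2-enyl]benzaldehyde
Conditions: TBSCl (1.05 equiv), imidazole, CH2Cl2, 0 °C
Reagents that add atoms: tert-butyldimethylsilyl chloride, CC(C)(C)[Si](C)(C)Cl
Why: Selective silylation should occur at the C4 hydroxyl, because the C2 hydroxyl is held in a hydrogen bond to the aldehyde and is flanked by two substituents.

Step 10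
Reactants: 15 4-(tert-butyldimethylsilyloxy)-2-hydroxy-3-[(Z)-4-(tert-butyldiphenylsilyloxy)-3-methylbut-2-enyl]benzaldehyde
Product: 16 2-(dimethoxymethyl)-5-(tert-butyldimethylsilyloxy)-6-[(Z)-4-(tert-butyldiphenylsilyloxy)-3-methylbut-2-enyl]phenol
Conditions: HC(OMe)3 (excess), PPTS (5 mol %), CH2Cl2, rt; then Et3N, evaporation; used without chromatography
Reagents that add atoms: trimethyl orthoformate, COC(OC)OC
Why: Acid-catalysed acetalisation with the orthoformate gives the quinone methide precursor; the electron-rich, labile acetal is neutralised, freed of volatiles and taken on directly.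

Step 11
Reactants: 17 3,4-dihydroxybenzaldehyde
Product: 18 3,4-bis(tert-butyldimethylsilyloxy)benzaldehyde
Conditions: TBSCl (2.5 equiv), imidazole, DMF, rt
Reagents that add atoms: tert-butyldimethylsilyl chloride, CC(C)(C)[Si](C)(C)Cl
Why: Imidazole-promoted silylation of both catechol hydroxyls.

Step 12
Reactants: 18 3,4-bis(tert-butyldimethylsilyloxy)benzaldehyde
Product: 19 3,4-bis(tert-butyldimethylsilyloxy)styrene
Conditions: MePPh3Br, n-BuLi, THF, 0 °C; then 18, 0 °C→rt
Reagents that add atoms: methyltriphenylphosphonium bromide, C[P+](c1ccccc1)(c1ccccc1)c1ccccc1.[Br-]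
Why: Wittig methylenation of the aromatic aldehyde; the ylide is preformed, so the aryl silyl ethers should not meet free base.

Step 13
Reactants: 16 2-(dimethoxymethyl)-5-(tert-butyldimethylsilyloxy)-6-[(Z)-4-(tert-butyldiphenylsilyloxy)-3-methylbut-2-enyl]phenol; 19 3,4-bis(tert-butyldimethylsilyloxy)styrene
Product: 21 (2S,4S)-2-[3,4-bis(tert-butyldimethylsilyloxy)phenyl]-7-(tert-butyldimethylsilyloxy)-8-[(Z)-4-(tert-butyldiphenylsilyloxy)-3-methylbut-2-enyl]-4-methoxychroman (2,4-cis), via 4-methoxy ortho-quinone methide 20 (not isolated)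
Conditions: IDPi (5 mol %) of the handedness required for the (2S) series, 19 (2 equiv), 5 Å molecular sieves, toluene, −40 °C
Reagents that add atoms: none
Why: Proposed new method: the strong, confined acid should ionise the acetal (methanol is taken up by the sieves) to the O-protonated form of the 4-methoxy ortho-quinone methide 20, ion-paired with the chiral anion at O1, and the terminal CH2 of styrene 19, made nucleophilic by its para silyloxy group, should attack C4 while O1 captures the benzylic cation growing at C2, an asynchronous concerted inverse-electron-demand oxa-[4+2] addition. The closest known reaction types are chiral Brønsted acid catalysed [4+2] additions of ortho-quinone methides to styrenes, imidodiphosphorimidate-catalysed hetero-Diels–Alder reactions of styrenes with cationic heterodienes, and the racemic Lewis acid route from salicylaldehyde acetals and styrenes to cis-4-methoxyflavans; an enantioselective intermolecular version with an acetal-derived 4-alkoxy quinone methide is not established. Ring C closes as a six-membered pyran by intermolecular [4+2] annulation, the C3–C4 bond leading and the O1–C2 bond completing the ring. The 2,4-cis relation should follow from an endo approach of the aryl group to the E quinone methide, and the absolute configuration at C2 (S) and C4 (S) from the chiral counter-anion, which shields one face of the planar quinone methide. Regiochemistry is fixed by the polarity of the partners (electrophilic C4, nucleophilic styrene CH2), and the C7 silyloxy group para to C4 should let acetal ionisation outrun protonation of the styrene or of the side-chain alkene. The C4 methoxy group holds the ketone oxidation level, so the C4 configuration has no later consequence.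

Step 14
Reactants: 21 (2S,4S)-2-[3,4-bis(tert-butyldimethylsilyloxy)phenyl]-7-(tert-butyldimethylsilyloxy)-8-[(Z)-4-(tert-butyldiphenylsilyloxy)-3-methylbut-2-enyl]-4-methoxychroman
Product: 22 (S)-2-[3,4-bis(tert-butyldimethylsilyloxy)phenyl]-7-(tert-butyldimethylsilyloxy)-8-[(Z)-4-(tert-butyldiphenylsilyloxy)-3-methylbut-2-enyl]chroman-4-one
Conditions: 2,3-dichloro-5,6-dicyano-1,4-benzoquinone (DDQ, 1.5 equiv), CH2Cl2/pH 7 phosphate buffer (10:1), 0 °C→rt
Reagents that add atoms: water, O
Why: DDQ oxidation of a benzylic methyl ether: hydride abstraction from the pseudo-axial C4–H, which is aligned with the ring A π system and activated by O1, the C7 silyloxy group and the methoxy group, should give an oxocarbenium ion that water converts through the hemiketal into the ketone, while C2–H and the twisted benzylic CH2 at C8 should react more slowly, so C2 stays S.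

Step 15
Reactants: 22 (S)-2-[3,4-bis(tert-butyldimethylsilyloxy)phenyl]-7-(tert-butyldimethylsilyloxy)-8-[(Z)-4-(tert-butyldiphenylsilyloxy)-3-methylbut-2-enyl]chroman-4-one
Product: 23 (S)-2-(3,4-dihydroxyphenyl)-7-hydroxy-8-[(Z)-4-hydroxy-3-methylbut-2-enyl]chroman-4-one (target)
Conditions: HF·pyridine, pyridine, THF, 0 °C→rt
Reagents that add atoms: none
Why: Fluoride-driven cleavage of all four Si–O bonds (global desilylation) under buffered, weakly acidic conditions should avoid both the phenoxide-induced retro-oxa-Michael ring opening that would racemise C2 and acid-induced cyclisation of the side chain onto the C7 hydroxyl.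

**Compound list**

1 | propargyl alcohol | C#CCO | starting material
2 | bromomagnesium (Z)-3-(bromomagnesio)-2-methylprop-2-en-1-olate | C/C(CO[Mg]Br)=C/[Mg]Br | intermediate
3 | (Z)-3-iodo-2-methylprop-2-en-1-ol | I/C=C(/C)CO | intermediate
4 | (Z)-tert-butyl[(3-iodo-2-methylprop-2-en-1-yl)oxy]diphenylsilane | I/C=C(/C)CO[Si](c1ccccc1)(c1ccccc1)C(C)(C)C | intermediate
5 | (Z)-3-(tert-butyldiphenylsilyloxy)-2-methylprop-1-enyllithium | [Li]/C=C(/C)CO[Si](c1ccccc1)(c1ccccc1)C(C)(C)C | intermediate
6 | (Z)-4-(tert-butyldiphenylsilyloxy)-3-methylbut-2-en-1-ol | OC/C=C(/C)CO[Si](c1ccccc1)(c1ccccc1)C(C)(C)C | intermediate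
7 | (Z)-[(4-bromo-2-methylbut-2-en-1-yl)oxy](tert-butyl)diphenylsilane | BrC/C=C(/C)CO[Si](c1ccccc1)(c1ccccc1)C(C)(C)C | intermediate
8 | 2,4-dihydroxybenzaldehyde | O=Cc1ccc(O)cc1O | starting material
9 | 2,4-bis(methoxymethoxy)benzaldehyde | O=Cc1ccc(OCOC)cc1OCOC | intermediate
10 | 1-(dimethoxymethyl)-2,4-bis(methoxymethoxy)benzene | COC(OC)c1ccc(OCOC)cc1OCOC | intermediate
11 | 3-(dimethoxymethyl)-2,6-bis(methoxymethoxy)phenyllithium | COC(OC)c1ccc(OCOC)c([Li])c1OCOC | intermediate
12 | 3-(dimethoxymethyl)-2,6-bis(methoxymethoxy)phenylcopper | COC(OC)c1ccc(OCOC)c([Cu])c1OCOC | intermediate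
13 | 1-(dimethoxymethyl)-2,4-bis(methoxymethoxy)-3-[(Z)-4-(tert-butyldiphenylsilyloxy)-3-methylbut-2-enyl]benzene | COC(OC)c1ccc(OCOC)c(C/C=C(/C)CO[Si](c2ccccc2)(c2ccccc2)C(C)(C)C)c1OCOC | intermediate
14 | 2,4-dihydroxy-3-[(Z)-4-(tert-butyldiphenylsilyloxy)-3-methylbut-2-enyl]benzaldehyde | O=Cc1ccc(O)c(C/C=C(/C)CO[Si](c2ccccc2)(c2ccccc2)C(C)(C)C)c1O | intermediate
15 | 4-(tert-butyldimethylsilyloxy)-2-hydroxy-3-[(Z)-4-(tert-butyldiphenylsilyloxy)-3-methylbut-2-enyl]benzaldehyde | O=Cc1ccc(O[Si](C)(C)C(C)(C)C)c(C/C=C(/C)CO[Si](c2ccccc2)(c2ccccc2)C(C)(C)C)c1O | intermediate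
16 | 2-(dimethoxymethyl)-5-(tert-butyldimethylsilyloxy)-6-[(Z)-4-(tert-butyldiphenylsilyloxy)-3-methylbut-2-enyl]phenol | COC(OC)c1ccc(O[Si](C)(C)C(C)(C)C)c(C/C=C(/C)CO[Si](c2ccccc2)(c2ccccc2)C(C)(C)C)c1O | intermediate
17 | 3,4-dihydroxybenzaldehyde | O=Cc1ccc(O)c(O)c1 | starting material
18 | 3,4-bis(tert-butyldimethylsilyloxy)benzaldehyde | O=Cc1ccc(O[Si](C)(C)C(C)(C)C)c(O[Si](C)(C)C(C)(C)C)c1 | intermediate
19 | 3,4-bis(tert-butyldimethylsilyloxy)styrene | C=Cc1ccc(O[Si](C)(C)C(C)(C)C)c(O[Si](C)(C)C(C)(C)C)c1 | intermediate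
20 | (E)-6-(methoxymethylene)-3-(tert-butyldimethylsilyloxy)-2-[(Z)-4-(tert-butyldiphenylsilyloxy)-3-methylbut-2-enyl]cyclohexa-2,4-dien-1-one | CO/C=C1\C=CC(O[Si](C)(C)C(C)(C)C)=C(C/C=C(/C)CO[Si](c2ccccc2)(c2ccccc2)C(C)(C)C)C1=O | intermediate
21 | (2S,4S)-2-[3,4-bis(tert-butyldimethylsilyloxy)phenyl]-7-(tert-butyldimethylsilyloxy)-8-[(Z)-4-(tert-butyldiphenylsilyloxy)-3-methylbut-2-enyl]-4-methoxychroman | C/C(=C/Cc1c(O[Si](C)(C)C(C)(C)C)ccc2c1O[C@H](c1ccc(O[Si](C)(C)C(C)(C)C)c(O[Si](C)(C)C(C)(C)C)c1)C[C@@H]2OC)CO[Si](c1ccccc1)(c1ccccc1)C(C)(C)C | intermediate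
22 | (S)-2-[3,4-bis(tert-butyldimethylsilyloxy)phenyl]-7-(tert-butyldimethylsilyloxy)-8-[(Z)-4-(tert-butyldiphenylsilyloxy)-3-methylbut-2-enyl]chroman-4-one | C/C(=C/Cc1c(O[Si](C)(C)C(C)(C)C)ccc2c1O[C@H](c1ccc(O[Si](C)(C)C(C)(C)C)c(O[Si](C)(C)C(C)(C)C)c1)CC2=O)CO[Si](c1ccccc1)(c1ccccc1)C(C)(C)C | intermediate
23 | (S)-2-(3,4-dihydroxyphenyl)-7-hydroxy-8-[(Z)-4-hydroxy-3-methylbut-2-enyl]chroman-4-one | C/C(=C/Cc1c(O)ccc2c1O[C@H](c1ccc(O)c(O)c1)CC2=O)CO | target

**Step count and risks**

Total step count: 15. Longest linear sequence: 11 steps (steps 1–4, 7–10, 13–15).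

Steps most likely to fail:

1. Step 13 (proposed new method). The chiral anion may discriminate poorly between the two faces of the quinone methide, or the styrene may approach partly exo. An exo adduct formed on the same quinone methide face carries the opposite C2 configuration, so it would have to be separated at the stage of 21 before oxidation. The acid may also oligomerise the electron-rich styrene or strip the C7 silyl group from the cationic intermediate. The fallback uses known chemistry and sets out from 16 and 19. With Sc(OTf)3 in CH2Cl2 the same two components should give the racemic cis-4-methoxyflavan F1 (the known Lewis acid route from salicylaldehyde acetals and styrenes). DDQ oxidation as in step 14 should then give the racemic silylated flavanone F2. This is resolved kinetically by asymmetric transfer hydrogenation with RuCl[(R,R)-TsDPEN](p-cymene) and HCO2H/Et3N in EtOAc, a known method for flavanones: the (2R) ketone should be reduced faster to the cis-(2R,4R)-flavan-4-ol F3, which is separated by chromatography from the unreacted (S) ketone. The route is rejoined at 22, at the cost of at most half of the material.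

2. Step 14. Hydride abstraction may occur at the wrong C–H bond (C2–H next to ring B, or the benzylic and allylic CH2 at C8), or oxidation may go further. The fallback sets out from 21. Solvolysis of the benzylic methyl ether with TsOH·H2O (cat.) in THF/H2O at rt, through the ring A stabilised C4 cation, should give the (2S)-flavan-4-ol F4 as a mixture of C4 epimers. Oxidation of the secondary alcohol with Dess–Martin periodinane and NaHCO3 in CH2Cl2 returns to 22.

3. Step 8. While the MOM ethers are being cleaved, a freed phenol may add to the side-chain alkene under acid catalysis (chroman formation), or the TBDPS ether may be lost. The fallback sets out from 13 and replaces protic solvolysis by silyl triflate mediated acetal exchange. Mild hydrolysis of the dimethyl acetal alone (PPTS, acetone/H2O, rt) should give 2,4-bis(methoxymethoxy)-3-[(Z)-4-(tert-butyldiphenylsilyloxy)-3-methylbut-2-enyl]benzaldehyde F5. Treatment with TMSOTf and 2,2'-bipyridyl in CH2Cl2 at 0 °C should convert the aryl MOM ethers into the bis(trimethylsilyl) ether F6, which is not isolated; addition of water hydrolyses it at near-neutral pH and returns to 14.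

Further compounds
F1 | step 13 | racemic 2,4-cis-2-[3,4-bis(tert-butyldimethylsilyloxy)phenyl]-7-(tert-butyldimethylsilyloxy)-8-[(Z)-4-(tert-butyldiphenylsilyloxy)-3-methylbut-2-enyl]-4-methoxychroman (relative configuration 2S*,4S*; one enantiomer drawn) | C/C(=C/Cc1c(O[Si](C)(C)C(C)(C)C)ccc2c1O[C@H](c1ccc(O[Si](C)(C)C(C)(C)C)c(O[Si](C)(C)C(C)(C)C)c1)C[C@@H]2OC)CO[Si](c1ccccc1)(c1ccccc1)C(C)(C)C
F2 | step 13 | racemic 2-[3,4-bis(tert-butyldimethylsilyloxy)phenyl]-7-(tert-butyldimethylsilyloxy)-8-[(Z)-4-(tert-butyldiphenylsilyloxy)-3-methylbut-2-enyl]chroman-4-one | C/C(=C/Cc1c(O[Si](C)(C)C(C)(C)C)ccc2c1OC(c1ccc(O[Si](C)(C)C(C)(C)C)c(O[Si](C)(C)C(C)(C)C)c1)CC2=O)CO[Si](c1ccccc1)(c1ccccc1)C(C)(C)C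
F3 | step 13 | (2R,4R)-2-[3,4-bis(tert-butyldimethylsilyloxy)phenyl]-7-(tert-butyldimethylsilyloxy)-8-[(Z)-4-(tert-butyldiphenylsilyloxy)-3-methylbut-2-enyl]chroman-4-ol (2,4-cis) | C/C(=C/Cc1c(O[Si](C)(C)C(C)(C)C)ccc2c1O[C@@H](c1ccc(O[Si](C)(C)C(C)(C)C)c(O[Si](C)(C)C(C)(C)C)c1)C[C@H]2O)CO[Si](c1ccccc1)(c1ccccc1)C(C)(C)C
F4 | step 14 | (2S)-2-[3,4-bis(tert-butyldimethylsilyloxy)phenyl]-7-(tert-butyldimethylsilyloxy)-8-[(Z)-4-(tert-butyldiphenylsilyloxy)-3-methylbut-2-enyl]chroman-4-ol (mixture of C4 epimers) | C/C(=C/Cc1c(O[Si](C)(C)C(C)(C)C)ccc2c1O[C@H](c1ccc(O[Si](C)(C)C(C)(C)C)c(O[Si](C)(C)C(C)(C)C)c1)CC2O)CO[Si](c1ccccc1)(c1ccccc1)C(C)(C)C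
F5 | step 8 | 2,4-bis(methoxymethoxy)-3-[(Z)-4-(tert-butyldiphenylsilyloxy)-3-methylbut-2-enyl]benzaldehyde | COCOc1ccc(C=O)c(OCOC)c1C/C=C(/C)CO[Si](c1ccccc1)(c1ccccc1)C(C)(C)C
F6 | step 8 | 2,4-bis(trimethylsilyloxy)-3-[(Z)-4-(tert-butyldiphenylsilyloxy)-3-methylbut-2-enyl]benzaldehyde | C[Si](C)(C)Oc1ccc(C=O)c(O[Si](C)(C)C)c1C/C=C(/C)CO[Si](c1ccccc1)(c1ccccc1)C(C)(C)C
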